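**Strategy.** The cyclohexane is cut across two ring bonds, C1–C2 and C5–C6 (C1 is the quaternary carbon bearing methyl and acyl, C2 the CH bearing the 3-oxobutyl chain, C3 the CMe2 carbon). A catalytic enantioselective Diels–Alder reaction joins an isopropenyl ketone that already carries the complete citronellate glyceride chain with an (E)-1-alkyl-2-methylbutadiene and sets C1, C2 and their cis relationship in one operation. It exploits the vicinal placement of the C1 acyl group and the C2 side chain on the six-membered ring, the signature of an ortho, endo cycloadduct. Iron-mediated hydromethylation of the remaining C3=C4 alkene then completes the gem-dimethyl carbon.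

Key step: step 5

Remark: ring locants C1–C6 are those of the cyclohexane in the name of the target. The sense of induction of the chiral Lewis acid on this α-methyl enone is established in an analytical run; the route is written for the catalyst enantiomer that delivers the drawn ring series.

**Step 1**
Reactants: 1 (R)-citronellic acid; 2 (S)-solketal
Product: 3 [(4R)-2,2-dimethyl-1,3-dioxolan-4-yl]methyl (3R)-3,7-dimethyloct-6-enoate
Conditions: DCC, 4-(dimethylamino)pyridine (cat.), CH2Cl2, 0 °C → rt
Reagents that add atoms: none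
Why: Steglich esterification of an unhindered acid with a primary alcohol should proceed without touching either stereocentre (the dioxolane descriptor changes from S to R only through the priority rules).

**Step 2**
Reactants: 3
Product: 6 [(4R)-2,2-dimethyl-1,3-dioxolan-4-yl]methyl (3R)-3,7-dimethyl-6-oxooct-7-enoate, via allylic hydroperoxide 4 (not isolated), via allylic peroxyacetate 5 (not isolated)
Conditions: O2, 5,10,15,20-tetraphenylporphyrin (cat.), visible light, CH2Cl2, 0 °C; then Ac2O, pyridine, 4-(dimethylamino)pyridine (cat.), 0 °C → rt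
Reagents that add atoms: dioxygen, O=O
Why: A Schenck ene reaction of singlet oxygen at the trisubstituted alkene followed by Kornblum–DeLaMare-type dehydration of the secondary hydroperoxide should give the isopropenyl ketone with all ten carbons retained; the tertiary hydroperoxide regioisomer, which is expected alongside, cannot eliminate and is removed by chromatography.

**Step 3**
Reactants: 7 3-methyl-2,5-dihydrothiophene 1,1-dioxide (3-methyl-3-sulfolene); 8 2-(2-bromoethyl)-2-methyl-1,3-dioxolane
Product: 9 3-methyl-2-[2-(2-methyl-1,3-dioxolan-2-yl)ethyl]-2,5-dihydrothiophene 1,1-dioxide (racemic)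
Conditions: LiN(SiMe3)2 (added last to the mixture of 7 and 8), THF–HMPA, −78 °C
Reagents that add atoms: none
Why: Deprotonation should give the allyl-type α-sulfonyl anion at C2, which keeps negative charge off the methyl-bearing carbon, and in-situ SN2 alkylation by the primary bromide traps it before ring-opening; the new stereocentre is racemic and is destroyed in step 4.

**Step 4**
Reactants: 9
Product: 10 2-methyl-2-[(3E)-4-methylhexa-3,5-dien-1-yl]-1,3-dioxolane
Conditions: toluene, pyridine (cat.), 110 °C, N2 sweep
Reagents that add atoms: none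
Why: Thermal cheletropic extrusion of SO2 is disrotatory and turns the C2 substituent outward, so only the (E)-diene should form.

**Step 5 (key step)**
Reactants: 6 isopropenyl ketone; 10 (E)-diene
Product: 11 [(4R)-2,2-dimethyl-1,3-dioxolan-4-yl]methyl (3R)-6-{(1R,2S)-1,3-dimethyl-2-[2-(2-methyl-1,3-dioxolan-2-yl)ethyl]cyclohex-3-en-1-yl}-3-methyl-6-oxohexanoate
Conditions: 3,3-diphenyl-1-(o-tolyl)tetrahydro-1H,3H-pyrrolo[1,2-c][1,3,2]oxazaborole (20 mol %, using the enantiomer that gives the 1R,2S ring of 11), HN(SO2CF3)2 (20 mol %), CH2Cl2, −78 → −20 °C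
Reagents that add atoms: none
Why: Coordination of the ketone of 6 to the cationic chiral boron Lewis acid lowers the enone LUMO, and a concerted, asynchronous [4π+2π] cycloaddition with s-cis 10 follows, in which the CH2 terminus of the diene bonds to the enone β-CH2 (ring C5–C6) and the alkyl-bearing terminus to the α-carbon (ring C1–C2). The closest known reaction type is the oxazaborolidinium-catalysed enantioselective Diels–Alder reaction of α,β-unsaturated ketones and 2-substituted acroleins with acyclic dienes. The cyclohexene is closed by an intermolecular suprafacial [4+2] cycloaddition that makes both ring bonds in one transition state. C1 (quaternary, R) is set by the catalyst, which must leave the Si face of the enone α-carbon open to the diene; C2 (S) follows from the endo orientation of the acyl group combined with the fixed E geometry of 10, which places acyl group and side chain cis. The step needs ortho regioselectivity, which the dominant 1-alkyl substituent (largest HOMO coefficient at the unsubstituted terminus) and the Lewis acid polarisation of the enone should secure against the weaker opposing 2-methyl effect; it needs endo selectivity, which the carbonyl–diene secondary interaction under Lewis acid catalysis should secure; and it needs facial selectivity, which rests on the catalyst antipode.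

**Step 6**
Reactants: 11
Product: 13 [(4R)-2,2-dimethyl-1,3-dioxolan-4-yl]methyl (3R)-3-methyl-6-oxo-6-{(1R,2S)-1,3,3-trimethyl-2-[2-(2-methyl-1,3-dioxolan-2-yl)ethyl]cyclohexyl}hexanoate, via sulfonyl hydrazide 12 (not isolated)
Conditions: Fe(acac)3 (50 mol %), PhSiH3, formaldehyde N-(octylsulfonyl)hydrazone, THF–MeOH, 0 °C → rt; then MeOH, 60 °C
Reagents that add atoms: formaldehyde N-(octylsulfonyl)hydrazone, C=NNS(=O)(=O)CCCCCCCC
Why: Hydrogen-atom transfer from an iron hydride to ring C4 should give the tertiary C3 radical, which adds to the hydrazone carbon (Markovnikov hydromethylation), and thermal loss of sulfinic acid and N2 from 12 leaves the second methyl group; C3 becomes CMe2, so no stereocentre is created, C1 and C2 are untouched, and any ketal lost in the warm methanol is inconsequential because step 7 removes both.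

**Step 7**
Reactants: 13
Product: 14 (2R)-2,3-dihydroxypropyl (3R)-3-methyl-6-oxo-6-[(1R,2S)-1,3,3-trimethyl-2-(3-oxobutyl)cyclohexyl]hexanoate
Conditions: 1 M aq. HCl, THF, 0 °C → rt
Reagents that add atoms: water, O
Why: Acid-catalysed hydrolysis should remove the dioxolane ketal and the acetonide in one operation, under conditions mild enough to leave the ester in place and to keep 1,2-acyl migration slow.

**Step 8**
Reactants: 14
Product: 15 (2R)-3-(acetyloxy)-2-hydroxypropyl (3R)-3-methyl-6-oxo-6-[(1R,2S)-1,3,3-trimethyl-2-(3-oxobutyl)cyclohexyl]hexanoate (target)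
Conditions: immobilised lipase B from Candida antarctica, vinyl acetate, tert-butyl methyl ether, rt
Reagents that add atoms: vinyl acetate, C=COC(C)=O
Why: Lipase-catalysed transesterification with an irreversible acyl donor should acetylate the primary hydroxyl of the 1,2-diol selectively under neutral conditions, leaving the secondary hydroxyl free and its configuration untouched.

**Compound list**

1 | (R)-citronellic acid, (3R)-3,7-dimethyloct-6-enoic acid | CC(C)=CCC[C@@H](C)CC(=O)O | starting material
2 | (S)-solketal, [(4S)-2,2-dimethyl-1,3-dioxolan-4-yl]methanol | OC[C@H]1COC(C)(C)O1 | starting material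
3 | [(4R)-2,2-dimethyl-1,3-dioxolan-4-yl]methyl (3R)-3,7-dimethyloct-6-enoate | CC(C)=CCC[C@@H](C)CC(=O)OC[C@H]1COC(C)(C)O1 | intermediate
4 | [(4R)-2,2-dimethyl-1,3-dioxolan-4-yl]methyl (3R)-6-hydroperoxy-3,7-dimethyloct-7-enoate (C6 epimers) | C=C(C)C(OO)CC[C@@H](C)CC(=O)OC[C@H]1COC(C)(C)O1 | intermediate (not isolated)
5 | [(4R)-2,2-dimethyl-1,3-dioxolan-4-yl]methyl (3R)-6-(acetylperoxy)-3,7-dimethyloct-7-enoate (C6 epimers) | C=C(C)C(OOC(C)=O)CC[C@@H](C)CC(=O)OC[C@H]1COC(C)(C)O1 | intermediate (not isolated)
6 | [(4R)-2,2-dimethyl-1,3-dioxolan-4-yl]methyl (3R)-3,7-dimethyl-6-oxooct-7-enoate | C=C(C)C(=O)CC[C@@H](C)CC(=O)OC[C@H]1COC(C)(C)O1 | intermediate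
7 | 3-methyl-2,5-dihydrothiophene 1,1-dioxide | CC1=CCS(=O)(=O)C1 | starting material
8 | 2-(2-bromoethyl)-2-methyl-1,3-dioxolane | CC1(CCBr)OCCO1 | starting material
9 | 3-methyl-2-[2-(2-methyl-1,3-dioxolan-2-yl)ethyl]-2,5-dihydrothiophene 1,1-dioxide (racemic) | CC1=CCS(=O)(=O)C1CCC1(C)OCCO1 | intermediate
10 | 2-methyl-2-[(3E)-4-methylhexa-3,5-dien-1-yl]-1,3-dioxolane | C=C/C(C)=C/CCC1(C)OCCO1 | intermediate
11 | [(4R)-2,2-dimethyl-1,3-dioxolan-4-yl]methyl (3R)-6-{(1R,2S)-1,3-dimethyl-2-[2-(2-methyl-1,3-dioxolan-2-yl)ethyl]cyclohex-3-en-1-yl}-3-methyl-6-oxohexanoate | CC1(OCCO1)CC[C@H]1C(C)=CCC[C@@]1(C)C(=O)CC[C@@H](C)CC(=O)OC[C@H]1COC(C)(C)O1 | intermediate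
12 | N'-alkyl octane-1-sulfonohydrazide formed from 11 by addition of H at ring C4 and of CH2NHNHSO2C8H17 at ring C3 (C3 epimers; ring C1 and C2 as in 11) | CC1(OCCO1)CC[C@H]1C(C)(CNNS(=O)(=O)CCCCCCCC)CCC[C@@]1(C)C(=O)CC[C@@H](C)CC(=O)OC[C@H]1COC(C)(C)O1 | intermediate (not isolated)
13 | [(4R)-2,2-dimethyl-1,3-dioxolan-4-yl]methyl (3R)-3-methyl-6-oxo-6-{(1R,2S)-1,3,3-trimethyl-2-[2-(2-methyl-1,3-dioxolan-2-yl)ethyl]cyclohexyl}hexanoate | CC1(OCCO1)CC[C@H]1C(C)(C)CCC[C@@]1(C)C(=O)CC[C@@H](C)CC(=O)OC[C@H]1COC(C)(C)O1 | intermediate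
14 | (2R)-2,3-dihydroxypropyl (3R)-3-methyl-6-oxo-6-[(1R,2S)-1,3,3-trimethyl-2-(3-oxobutyl)cyclohexyl]hexanoate | CC(=O)CC[C@H]1C(C)(C)CCC[C@@]1(C)C(=O)CC[C@@H](C)CC(=O)OC[C@H](O)CO | intermediate
15 | (2R)-3-(acetyloxy)-2-hydroxypropyl (3R)-3-methyl-6-oxo-6-[(1R,2S)-1,3,3-trimethyl-2-(3-oxobutyl)cyclohexyl]hexanoate | CC(=O)CC[C@H]1C(C)(C)CCC[C@@]1(C)C(=O)CC[C@@H](C)CC(=O)OC[C@H](O)COC(C)=O | target

**Step count.** Total: 8 steps. Longest linear sequence: 6 steps (steps 1, 2, 5, 6, 7, 8 from 1); the diene arm (steps 3 and 4) is made in parallel.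

**Steps most likely to fail**

1. Step 5. The α-methyl enone offers neither a formyl nor an α-vinyl C–H for the two-point binding that organises simpler dienophiles on this catalyst, so facial discrimination may be poor. The 2-methyl group of the diene opposes the ortho-directing 1-alkyl group, so regiochemistry may leak. The cationic Lewis acid may also ionise the ketals. Fallback: setting out again from 6 and 10, the cycloaddition is run without chiral control (Me2AlCl, CH2Cl2, −78 → −40 °C). This should give the ortho, endo adduct as 11 together with its ring-antipodal diastereomer, [(4R)-2,2-dimethyl-1,3-dioxolan-4-yl]methyl (3R)-6-{(1S,2R)-1,3-dimethyl-2-[2-(2-methyl-1,3-dioxolan-2-yl)ethyl]cyclohex-3-en-1-yl}-3-methyl-6-oxohexanoate F1. The two are separated by preparative HPLC on a polysaccharide chiral stationary phase, and the route is rejoined at 11.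

2. Step 6. The hindered tertiary ring radical may be reduced to the simple hydrogenated cyclohexane, or may abstract a hydrogen intramolecularly, faster than it is trapped by the hydrazone; the hydrazide may also fragment incompletely. Fallback: setting out from 11, Simmons–Smith cyclopropanation of the C3=C4 alkene (Et2Zn, CH2I2, CH2Cl2, 0 °C → rt) should give the cyclopropane [(4R)-2,2-dimethyl-1,3-dioxolan-4-yl]methyl (3R)-6-{1,3-dimethyl-2-[2-(2-methyl-1,3-dioxolan-2-yl)ethyl]bicyclo[4.1.0]heptan-3-yl}-3-methyl-6-oxohexanoate F2 (either cyclopropane face, other ring centres as in 11). Hydrogenolysis of its least hindered CH–CH2 bond (H2, PtO2, EtOAc–AcOH, rt) turns the bridging carbon into the second methyl group, and the route is rejoined at 13.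

3. Step 3. The sulfolenyl anion may ring-open before the unactivated primary bromide alkylates it, and alkylation at C5 or double alkylation may compete. Fallback: setting out from 8, Ganem oxidation (Me3NO, DMSO, rt → 50 °C) should give 3-(2-methyl-1,3-dioxolan-2-yl)propanal F3. An E-selective Wittig reaction with 2-(triphenylphosphoranylidene)propanal (toluene, 80 °C) gives (2E)-2-methyl-5-(2-methyl-1,3-dioxolan-2-yl)pent-2-enal F4. Wittig methylenation (Ph3P=CH2, THF, 0 °C) then gives the diene, so the route is rejoined at 10 and both 9 and step 4 are bypassed.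

**Further compounds**

F1 | step 5 | [(4R)-2,2-dimethyl-1,3-dioxolan-4-yl]methyl (3R)-6-{(1S,2R)-1,3-dimethyl-2-[2-(2-methyl-1,3-dioxolan-2-yl)ethyl]cyclohex-3-en-1-yl}-3-methyl-6-oxohexanoate | CC1(OCCO1)CC[C@@H]1C(C)=CCC[C@]1(C)C(=O)CC[C@@H](C)CC(=O)OC[C@H]1COC(C)(C)O1
F2 | step 6 | [(4R)-2,2-dimethyl-1,3-dioxolan-4-yl]methyl (3R)-6-{1,3-dimethyl-2-[2-(2-methyl-1,3-dioxolan-2-yl)ethyl]bicyclo[4.1.0]heptan-3-yl}-3-methyl-6-oxohexanoate | CC1(OCCO1)CC[C@H]1C2(C)CC2CC[C@@]1(C)C(=O)CC[C@@H](C)CC(=O)OC[C@H]1COC(C)(C)O1
F3 | step 3 | 3-(2-methyl-1,3-dioxolan-2-yl)propanal | O=CCCC1(C)OCCO1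
F4 | step 3 | (2E)-2-methyl-5-(2-methyl-1,3-dioxolan-2-yl)pent-2-enal | O=C/C(C)=C/CCC1(C)OCCO1
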